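**Strategy.** The depside ester is disconnected last; everything rests on building ring B from an open-chain vinyl diazo keto ester by a Danheiser benzannulation. In one operation the step forms C3–C4, C1–C2 and C4–C5 of ring B and exploits its unsymmetrical oxygenation: the C4 oxygen arrives as the ketene carbonyl and the C2 methoxy group on methoxyacetylene, so C2–OMe and a free C4–OH emerge differentiated, flanking the C1 carboxyl and C6 pentyl group already in place. The precursor is benzyl 2-diazo-4-methylidene-3-oxononanoate, made by diazoacetate aldol addition and oxidation. Acylation of C4–OH by benzyl-protected ring A acid and one global hydrogenolysis complete the target.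

Key step: step 5

Remark on the chemistry: the target has no stereocentre. Compounds 4 and 10 are racemic, and their stereocentres are destroyed in the events that follow. Methoxyacetylene (bp 23 °C) is assumed to be handled as a cold stock solution and used at once.

**Step 1**
Reactants: 1 heptanal
Product: 2 2-methylideneheptanal (2-pentylacrolein)
Conditions: 37% aq. CH2O, pyrrolidine (10 mol %), propionic acid (10 mol %), i-PrOH, 45 °C
Reagents that add atoms: formaldehyde, C=O
Why: Amine-catalysed Mannich condensation (α-methylenation of an aldehyde), in which the enamine of heptanal adds to the formaldehyde-derived iminium ion and β-elimination of the amine gives the 2-alkylacrolein without creating a stereocentre.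

**Step 2**
Reactants: 2 2-methylideneheptanal; 3 benzyl diazoacetate
Product: 4 benzyl 2-diazo-3-hydroxy-4-methylidenenonanoate (racemic)
Conditions: DBU (15 mol %), MeCN, 0 °C to rt
Reagents that add atoms: none
Why: DBU-catalysed aldol-type 1,2-addition of the diazoacetate carbanion to the aldehyde carbonyl, which should form the carbinol centre as a racemate that is removed in step 3.

**Step 3**
Reactants: 4 benzyl 2-diazo-3-hydroxy-4-methylidenenonanoate
Product: 5 benzyl 2-diazo-4-methylidene-3-oxononanoate
Conditions: 2-iodoxybenzoic acid (IBX, 1.5 equiv), DMSO, rt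
Reagents that add atoms: none
Why: IBX oxidation of a secondary allylic alcohol to the ketone under neutral conditions, which should leave the acid-sensitive diazo group and the 1,1-disubstituted alkene untouched.

**Step 4**
Reactants: 6 chloroacetaldehyde dimethyl acetal
Product: 8 methoxyacetylene, via sodium methoxyacetylide 7 (not isolated)
Conditions: NaNH2 (3 equiv), liquid NH3, −33 °C; evaporate NH3; cold saturated aq. NaCl, −20 °C; distil into a cold trap
Reagents that add atoms: none
Why: Base-induced β-elimination of methanol and then of HCl from the chloroacetal gives the ynol ether, which is held as its sodium acetylide until protonation on aqueous quench and distillation of the volatile alkyne.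

**Step 5**
Reactants: 5 benzyl 2-diazo-4-methylidene-3-oxononanoate; 8 methoxyacetylene
Product: 13 benzyl 4-hydroxy-2-methoxy-6-pentylbenzoate, via vinylketene 9 (not isolated), via vinylcyclobutenone 10 (not isolated), via dienylketene 11 (not isolated), via cyclohexa-2,4-dienone 12 (not isolated)
Conditions: 8 (4 equiv), hν (300 nm, Pyrex), ClCH2CH2Cl, 0 °C, sealed tube; then 80 °C
Reagents that add atoms: none
Why: Irradiation expels N2 and the hept-1-en-2-yl group migrates from the ketone carbon to the diazo carbon (photochemical Wolff rearrangement) to give ester-substituted vinylketene 9; the polarised ynol ether then adds across the ketene C=C in a [2+2] cycloaddition (its nucleophilic CH carbon to the ketene carbonyl carbon, its methoxy-bearing carbon to the ester-bearing carbon) to give cyclobutenone 10, which opens by 4π-electrocyclic cleavage to dienylketene 11, closes by 6π-electrocyclisation to dienone 12 and enolises to phenol 13. The closest known reaction type is the Danheiser benzannulation in its diazo ketone (Wolff) variant with alkoxy- or silyloxyacetylenes. Ring B is closed by thermal disrotatory 6π-electrocyclisation that forms C4–C5, after C3–C4 and C1–C2 have been made in the [2+2] event through a transient four-membered ring. No stereocentre is created in 13: the quaternary carbon of 10 is racemic and disappears on ring opening, and only the dienylketene with the alkenyl group cis to the ketenyl group can cyclise, the other isomer returning reversibly to 10 at 80 °C. The step needs the [2+2] orientation, which the donor polarisation of methoxyacetylene secures so that the C4 phenol oxygen comes from the ketene and the C2 methoxy group from the alkyne, and it needs closure at carbon and not at the ester oxygen (no hetero-[4+2] pyranone), which is expected because an ester carbonyl is a poor heterodiene terminus and alkoxycarbonyl ketenes typically give four-membered adducts. Low temperature, excess alkyne and filtered 300 nm light should limit ketene dimerisation and secondary photolysis of the benzyl ester and the phenol.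

**Step 6**
Reactants: 14 olivetol
Product: 16 2,4-dihydroxy-6-pentylbenzaldehyde, via iminium chloride 15 (not isolated)
Conditions: POCl3, DMF, 0 °C to rt; then H2O, 50 °C
Reagents that add atoms: N,N-dimethylformamide, CN(C)C=O; water, O
Why: Vilsmeier–Haack formylation, in which the chloroiminium electrophile attacks the ring carbon para to one hydroxyl and ortho to the other (next to the pentyl group) in preference to the carbon between the two hydroxyls, and the aryl iminium salt is hydrolysed on work-up.

**Step 7**
Reactants: 16 2,4-dihydroxy-6-pentylbenzaldehyde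
Product: 17 2,4-bis(benzyloxy)-6-pentylbenzaldehyde
Conditions: BnBr (2.5 equiv), K2CO3, DMF, 60 °C
Reagents that add atoms: benzyl bromide, BrCc1ccccc1
Why: Williamson ether synthesis, in which excess benzyl bromide in warm DMF should alkylate the free 4-hydroxyl and the chelated 2-hydroxyl alike.

**Step 8**
Reactants: 17 2,4-bis(benzyloxy)-6-pentylbenzaldehyde
Product: 18 2,4-bis(benzyloxy)-6-pentylbenzoic acid
Conditions: NaClO2, NaH2PO4, 2-methyl-2-butene, t-BuOH/THF/H2O, rt
Reagents that add atoms: sodium chlorite, [Na+].[O-]Cl=O
Why: Pinnick oxidation of the hindered aryl aldehyde to the acid, with the alkene scavenger removing hypochlorous acid so that the electron-rich ring and the benzyl ethers are spared.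

**Step 9**
Reactants: 18 2,4-bis(benzyloxy)-6-pentylbenzoic acid; 13 benzyl 4-hydroxy-2-methoxy-6-pentylbenzoate
Product: 20 4-[(benzyloxy)carbonyl]-3-methoxy-5-pentylphenyl 2,4-bis(benzyloxy)-6-pentylbenzoate, via acid chloride 19 (not isolated)
Conditions: (COCl)2, DMF (cat.), CH2Cl2, 0 °C to rt; evaporate; then 13, Et3N, DMAP (cat.), CH2Cl2, 0 °C to rt
Reagents that add atoms: none
Why: DMF-catalysed conversion of the acid into its chloride followed by DMAP-catalysed acyl transfer to the C4 hydroxyl, the only free hydroxyl of 13, should give the aryl ester (depside) bond.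

**Step 10**
Reactants: 20 4-[(benzyloxy)carbonyl]-3-methoxy-5-pentylphenyl 2,4-bis(benzyloxy)-6-pentylbenzoate
Product: 21 4-[(2,4-dihydroxy-6-pentylbenzoyl)oxy]-2-methoxy-6-pentylbenzoic acid (target)
Conditions: H2 (1 atm), 10% Pd/C, EtOAc, rt
Reagents that add atoms: none
Why: Heterogeneous hydrogenolysis should cleave the three benzylic C–O bonds (two ethers and one ester) while the aryl ester linkage, which has no benzylic C–O bond, and the methyl ether remain.

**Compound list**
1 | heptanal | CCCCCCC=O | starting material
2 | 2-methylideneheptanal | CCCCCC(=C)C=O | intermediate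
3 | benzyl diazoacetate | [N-]=[N+]=CC(=O)OCc1ccccc1 | starting material
4 | benzyl 2-diazo-3-hydroxy-4-methylidenenonanoate (racemic) | CCCCCC(=C)C(O)C(=[N+]=[N-])C(=O)OCc1ccccc1 | intermediate
5 | benzyl 2-diazo-4-methylidene-3-oxononanoate | CCCCCC(=C)C(=O)C(=[N+]=[N-])C(=O)OCc1ccccc1 | intermediate
6 | chloroacetaldehyde dimethyl acetal (2-chloro-1,1-dimethoxyethane) | COC(CCl)OC | starting material
7 | sodium methoxyacetylide | [Na+].[C-]#COC | intermediate
8 | methoxyacetylene | C#COC | intermediate
9 | benzyl 3-methylidene-2-(oxomethylidene)octanoate (vinylketene) | CCCCCC(=C)C(=C=O)C(=O)OCc1ccccc1 | intermediate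
10 | benzyl 1-(hept-1-en-2-yl)-2-methoxy-4-oxocyclobut-2-ene-1-carboxylate (racemic) | CCCCCC(=C)C1(C(=O)OCc2ccccc2)C(OC)=CC1=O | intermediate
11 | benzyl (2Z)-2-(hept-1-en-2-yl)-3-methoxy-5-oxopenta-2,4-dienoate (dienylketene) | CCCCCC(=C)/C(C(=O)OCc1ccccc1)=C(/OC)C=C=O | intermediate
12 | benzyl 6-methoxy-4-oxo-2-pentylcyclohexa-1,5-diene-1-carboxylate | CCCCCC1=C(C(=O)OCc2ccccc2)C(OC)=CC(=O)C1 | intermediate
13 | benzyl 4-hydroxy-2-methoxy-6-pentylbenzoate | CCCCCc1cc(O)cc(OC)c1C(=O)OCc1ccccc1 | intermediate
14 | olivetol (5-pentylbenzene-1,3-diol) | CCCCCc1cc(O)cc(O)c1 | starting material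
15 | [(2,4-dihydroxy-6-pentylphenyl)methylidene]dimethyliminium chloride | CCCCCc1cc(O)cc(O)c1C=[N+](C)C.[Cl-] | intermediate
16 | 2,4-dihydroxy-6-pentylbenzaldehyde | CCCCCc1cc(O)cc(O)c1C=O | intermediate
17 | 2,4-bis(benzyloxy)-6-pentylbenzaldehyde | CCCCCc1cc(OCc2ccccc2)cc(OCc2ccccc2)c1C=O | intermediate
18 | 2,4-bis(benzyloxy)-6-pentylbenzoic acid | CCCCCc1cc(OCc2ccccc2)cc(OCc2ccccc2)c1C(=O)O | intermediate
19 | 2,4-bis(benzyloxy)-6-pentylbenzoyl chloride | CCCCCc1cc(OCc2ccccc2)cc(OCc2ccccc2)c1C(=O)Cl | intermediate
20 | 4-[(benzyloxy)carbonyl]-3-methoxy-5-pentylphenyl 2,4-bis(benzyloxy)-6-pentylbenzoate | CCCCCc1cc(OCc2ccccc2)cc(OCc2ccccc2)c1C(=O)Oc1cc(CCCCC)c(C(=O)OCc2ccccc2)c(OC)c1 | intermediate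
21 | 4-[(2,4-dihydroxy-6-pentylbenzoyl)oxy]-2-methoxy-6-pentylbenzoic acid | CCCCCc1cc(O)cc(O)c1C(=O)Oc1cc(CCCCC)c(C(=O)O)c(OC)c1 | target

**Step count.** Total: 10 steps. Longest linear sequence: 6 steps (1, 2, 3, 5, 9, 10).

**Steps most likely to fail**

Step 5. The ketene may be captured through its ester carbonyl (closure at oxygen to a pyranone) or may dimerise, the volatile alkyne may be lost from solution, or the product may be degraded by further photolysis. The fallback abandons the annulation and differentiates the two oxygens of a preformed ring by protecting-group chemistry. Setting out from aldehyde 16, the non-chelated 4-hydroxyl would be allylated selectively (allyl bromide 1.05 equiv, K2CO3, acetone, rt) to 2-hydroxy-6-pentyl-4-(prop-2-en-1-yloxy)benzaldehyde F1. The chelated 2-hydroxyl would then be methylated (MeI, K2CO3, DMF, 50 °C) to 2-methoxy-6-pentyl-4-(prop-2-en-1-yloxy)benzaldehyde F2. Pinnick oxidation (NaClO2, NaH2PO4, 2-methyl-2-butene) would give 2-methoxy-6-pentyl-4-(prop-2-en-1-yloxy)benzoic acid F3, and carboxylate alkylation (BnBr, K2CO3, DMF, rt) would give benzyl 2-methoxy-6-pentyl-4-(prop-2-en-1-yloxy)benzoate F4. Allyl transfer to morpholine with Pd(PPh3)4 in THF would return to the route at phenol 13.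

Step 2. The enal may undergo conjugate addition or oligomerisation under the amidine base, or the adduct may revert by retro-aldol cleavage before oxidation. The fallback installs the diazo group by diazo transfer instead of carrying it in on the nucleophile. Setting out from enal 2, Pinnick oxidation would give 2-methylideneheptanoic acid F5. Activation with 1,1'-carbonyldiimidazole in THF, then C-acylation and decarboxylation with monobenzyl malonate, MgCl2 and Et3N, would give benzyl 4-methylidene-3-oxononanoate F6. Regitz diazo transfer (4-acetamidobenzenesulfonyl azide, Et3N, MeCN, 0 °C) would rejoin the route at diazo keto ester 5.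

Step 9. Acyl transfer to the phenol may be slow because both positions ortho to the acyl chloride are blocked, so hydrolysis or loss of the ortho benzyl ether could compete. The fallback uses an acyl donor with a free, hydrogen-bonded ortho hydroxyl and a carbodiimide condensation, as in classical depside synthesis. Setting out from aldehyde 16, selective benzylation of the non-chelated hydroxyl (BnBr 1.0 equiv, K2CO3, acetone, rt) would give 4-(benzyloxy)-2-hydroxy-6-pentylbenzaldehyde F7. Oxidation with NaClO2, NaH2PO4 and 2-methyl-2-butene would give 4-(benzyloxy)-2-hydroxy-6-pentylbenzoic acid F8. Condensation of F8 with phenol 13 using N,N'-dicyclohexylcarbodiimide in toluene at rt would give 4-[(benzyloxy)carbonyl]-3-methoxy-5-pentylphenyl 4-(benzyloxy)-2-hydroxy-6-pentylbenzoate F9. Hydrogenolysis (H2, Pd/C, EtOAc) would then arrive directly at target 21.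

**Further compounds**
F1 | step 5 | 2-hydroxy-6-pentyl-4-(prop-2-en-1-yloxy)benzaldehyde | CCCCCc1cc(OCC=C)cc(O)c1C=O
F2 | step 5 | 2-methoxy-6-pentyl-4-(prop-2-en-1-yloxy)benzaldehyde | CCCCCc1cc(OCC=C)cc(OC)c1C=O
F3 | step 5 | 2-methoxy-6-pentyl-4-(prop-2-en-1-yloxy)benzoic acid | CCCCCc1cc(OCC=C)cc(OC)c1C(=O)O
F4 | step 5 | benzyl 2-methoxy-6-pentyl-4-(prop-2-en-1-yloxy)benzoate | CCCCCc1cc(OCC=C)cc(OC)c1C(=O)OCc1ccccc1
F5 | step 2 | 2-methylideneheptanoic acid | CCCCCC(=C)C(=O)O
F6 | step 2 | benzyl 4-methylidene-3-oxononanoate | CCCCCC(=C)C(=O)CC(=O)OCc1ccccc1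
F7 | step 9 | 4-(benzyloxy)-2-hydroxy-6-pentylbenzaldehyde | CCCCCc1cc(OCc2ccccc2)cc(O)c1C=O
F8 | step 9 | 4-(benzyloxy)-2-hydroxy-6-pentylbenzoic acid | CCCCCc1cc(OCc2ccccc2)cc(O)c1C(=O)O
F9 | step 9 | 4-[(benzyloxy)carbonyl]-3-methoxy-5-pentylphenyl 4-(benzyloxy)-2-hydroxy-6-pentylbenzoate | CCCCCc1cc(OCc2ccccc2)cc(O)c1C(=O)Oc1cc(CCCCC)c(C(=O)OCc2ccccc2)c(OC)c1
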